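## Retrosynthetic overview
1. Target 18 ⇐ bis-silyl quinone 17 (desilylation) ⇐ hexasubstituted phenol 15 (oxidative demethylation). The quinone is assembled one oxidation level lower, as a protected 1,2,4,5-tetraoxygenated benzene.
2. Key disconnection of 15: cut the bond from the pentadecyl-bearing ring carbon to its C–OH neighbour, and the bond from its other neighbour (C–O) to the next C–O carbon, the one beside C–CH3. This leaves a C2 unit (silyl ynol ether 10) and a C4 unit (cyclobutenone 6, reacting as its vinylketene), joined in one thermal pericyclic cascade.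
3. Enabling feature: ring carbons 1, 2, 4 and 5 all carry oxygen, and carbons 3 and 6 carry methyl and pentadecyl. The pair C(pentadecyl)–C(O) is therefore a latent polarised alkyl–C≡C–O unit flanked by two oxygenated carbons, which map onto the ketene C=O carbon and the methoxy-bearing ketene carbon. The proton shift between the two identical quinone tautomers makes each C–OH/C=O pair interchangeable, so the oxygens need only be placed, not differentiated.
4. 6 comes from dimethyl squarate 1 (reduction, silylation, MeLi addition with carbonyl transposition). 10 comes from ethyl palmitate 7 and CH2Br2 through the ynolate.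
5. Ring order: the four-membered ring is bought with 1 and sacrificed. The six-membered carbocycle is the only ring made (step 5).

Key step: step 5

Remark: the target is achiral, so all stereocentres of the intermediates are carried racemic. The tautomer obtained in step 7 is the same compound as the target as drawn.

## Route

Step 1
Reactants: 1 dimethyl squarate (3,4-dimethoxycyclobut-3-ene-1,2-dione)
Product: 2 (±)-4-hydroxy-2,3-dimethoxycyclobut-2-en-1-one
Conditions: LiAlH(Ot-Bu)3 (1.05 equiv), THF, −78 to −20 °C; then H2O, 0 °C
Reagents that add atoms: none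
Why: Chemoselective 1,2-hydride reduction of one of the two equivalent vinylogous-ester carbonyls by the bulky, mild LiAlH(Ot-Bu)3 is the established entry to 4-hydroxycyclobutenones from squarate esters, the alkoxide resisting a second reduction at low temperature; the new stereocentre arises racemic and is erased in step 5.

Step 2
Reactants: 2 (±)-4-hydroxy-2,3-dimethoxycyclobut-2-en-1-one
Product: 3 (±)-4-[(tert-butyldimethylsilyl)oxy]-2,3-dimethoxycyclobut-2-en-1-one
Conditions: TBSCl, imidazole, DMF, 0 to 25 °C
Reagents that add atoms: tert-butyldimethylsilyl chloride, CC(C)(C)[Si](C)(C)Cl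
Why: Standard silyl ether formation on a secondary alcohol under mild imidazole conditions leaves the enol ethers untouched, blocks acid-triggered loss of methanol and installs the donor group that steers the later ring opening.

Step 3
Reactants: 3 (±)-4-[(tert-butyldimethylsilyl)oxy]-2,3-dimethoxycyclobut-2-en-1-one
Product: 6 (±)-4-[(tert-butyldimethylsilyl)oxy]-2-methoxy-3-methylcyclobut-2-en-1-one, via lithium alkoxide 4 (not isolated), via trifluoroacetate 5 (not isolated)
Conditions: MeLi, THF, −78 °C; (CF3CO)2O, −78 °C; then aq NaHCO3, −78 to 0 °C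
Reagents that add atoms: methyllithium, [Li]C; water, O
Why: 1,2-Addition of MeLi to the only carbonyl (enolisation at C4 would need an antiaromatic cyclobutadienolate), then trifluoroacetylation, ionisation to the methoxy-stabilised cyclobutenyl cation and hydrolysis constitute the known squarate-type 1,3-carbonyl transposition, so the carbonyl ends next to C–OMe and the methyl next to CH–OTBS; the carbinol stereocentre of 4 and 5 is lost again and C4 stays racemic.

Step 4
Reactants: 7 ethyl palmitate (ethyl hexadecanoate)
Product: 10 (heptadec-1-yn-1-yloxy)triisopropylsilane, via dibromo enolate 8 (not isolated), via lithium ynolate 9 (not isolated)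
Conditions: CH2Br2, lithium 2,2,6,6-tetramethylpiperidide (LiTMP, 2 equiv), THF, −78 °C; 7; n-BuLi, −78 to 25 °C; TIPSCl, −78 to 0 °C
Reagents that add atoms: dibromomethane, BrCBr; triisopropylsilyl chloride, CC(C)[Si](Cl)(C(C)C)C(C)C
Why: Kowalski ester homologation: LiCHBr2 is acylated by 7 and the second equivalent of LiTMP gives enolate 8, bromine–lithium exchange with n-BuLi sets off the carbenoid 1,2-shift of the pentadecyl group to ynolate 9, and the bulky TIPSCl silylates this ambident anion on oxygen rather than on carbon.

Step 5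
Reactants: 6 (±)-4-[(tert-butyldimethylsilyl)oxy]-2-methoxy-3-methylcyclobut-2-en-1-one; 10 (heptadec-1-yn-1-yloxy)triisopropylsilane
Product: 15 2-[(tert-butyldimethylsilyl)oxy]-4-methoxy-3-methyl-6-pentadecyl-5-[(triisopropylsilyl)oxy]phenol, via vinylketene 11 (not isolated), via vinylcyclobutenone 12 (not isolated), via dienylketene 13 (not isolated), via cyclohexadienone 14 (not isolated)
Conditions: 10 (1.3 equiv), toluene, sealed tube, argon, 80 to 110 °C
Reagents that add atoms: none
Why: Heat opens the four-membered ring of 6 by conrotatory 4π electrocyclic cleavage of the C(=O)–CH(OTBS) bond with the silyloxy donor turning outward, and the ketene C=C of vinylketene 11 adds ynol ether 10 in a polarity-matched [2+2] cycloaddition in which the pentadecyl-bearing alkyne carbon bonds to the ketene carbonyl carbon and the silyloxy-bearing alkyne carbon bonds to the methoxy-bearing ketene carbon, so both new ring bonds arise in this one event. Vinylcyclobutenone 12 then reopens (4π) with the methoxy group on its quaternary carbon turning outward, which places the silyloxyvinyl arm beside the new ketene of 13, and the six-membered carbocycle, the only ring closed for good, forms by disrotatory 6π electrocyclisation of 13 (restoring the bond cut at the start) to dienone 14, which enolises to phenol 15. The closest known reaction type is the Danheiser benzannulation of cyclobutenones with heteroatom-substituted alkynes in its silyloxyalkyne form. No stereocentre survives: those of 6, 12 and 14 are racemic, transient and erased by aromatisation, and the alkene geometries of 11 and 13 follow from donor-outward torquoselectivity. The selectivity needed is the head-to-tail orientation of the alkyne, which the strong O–C≡C polarisation of 10 secures against the electrophilic ketene carbonyl carbon, and even a leak through direct [4+2] addition to 11 would place oxygen, alkyl and methyl groups in the same ring pattern. A modest excess of 10 and moderate dilution should hold back ketene dimerisation and acylation of the hindered phenol by 11.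

Step 6
Reactants: 15 2-[(tert-butyldimethylsilyl)oxy]-4-methoxy-3-methyl-6-pentadecyl-5-[(triisopropylsilyl)oxy]phenol
Product: 17 2-[(tert-butyldimethylsilyl)oxy]-3-methyl-6-pentadecyl-5-[(triisopropylsilyl)oxy]cyclohexa-2,5-diene-1,4-dione, via quinol hemiketal 16 (not isolated)
Conditions: PhI(OAc)2 (1.1 equiv), MeCN/THF/H2O, 0 °C
Reagents that add atoms: water, O
Why: Oxidative dealkylation of a 4-methoxyphenol with the trivalent iodine reagent PhI(OAc)2: ligand exchange at the free phenol, attack of water at the methoxy-bearing para carbon and collapse of hemiketal 16 with loss of methanol should give the para-quinone, while the aryl silyl ethers tolerate the weakly acidic medium.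

Step 7
Reactants: 17 2-[(tert-butyldimethylsilyl)oxy]-3-methyl-6-pentadecyl-5-[(triisopropylsilyl)oxy]cyclohexa-2,5-diene-1,4-dione
Product: 18 2,5-dihydroxy-3-methyl-6-pentadecylcyclohexa-2,5-diene-1,4-dione
Conditions: HF (48% aq), MeCN/THF, 0 to 25 °C
Reagents that add atoms: none
Why: Fluoride-driven desilylation, fast here because both silyl ethers are vinylogous silyl esters of the quinone carbonyls, should set free the 2,5-dihydroxyquinone without changing the redox state, and no stereocentre is involved.

## Compound list
1 | dimethyl squarate (3,4-dimethoxycyclobut-3-ene-1,2-dione) | COC1=C(OC)C(=O)C1=O | starting material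
2 | (±)-4-hydroxy-2,3-dimethoxycyclobut-2-en-1-one | COC1=C(OC)C(O)C1=O | intermediate
3 | (±)-4-[(tert-butyldimethylsilyl)oxy]-2,3-dimethoxycyclobut-2-en-1-one | COC1=C(OC)C(O[Si](C)(C)C(C)(C)C)C1=O | intermediate
4 | lithium 4-[(tert-butyldimethylsilyl)oxy]-2,3-dimethoxy-1-methylcyclobut-2-en-1-olate (racemic, diastereomer mixture, not isolated) | COC1=C(OC)C(C)([O-])C1O[Si](C)(C)C(C)(C)C.[Li+] | intermediate
5 | 4-[(tert-butyldimethylsilyl)oxy]-2,3-dimethoxy-1-methylcyclobut-2-en-1-yl trifluoroacetate (racemic, diastereomer mixture, not isolated) | COC1=C(OC)C(C)(OC(=O)C(F)(F)F)C1O[Si](C)(C)C(C)(C)C | intermediate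
6 | (±)-4-[(tert-butyldimethylsilyl)oxy]-2-methoxy-3-methylcyclobut-2-en-1-one | COC1=C(C)C(O[Si](C)(C)C(C)(C)C)C1=O | intermediate
7 | ethyl palmitate (ethyl hexadecanoate) | CCCCCCCCCCCCCCCC(=O)OCC | starting material
8 | lithium 1,1-dibromoheptadec-1-en-2-olate (not isolated) | CCCCCCCCCCCCCCCC([O-])=C(Br)Br.[Li+] | intermediate
9 | lithium heptadec-1-yn-1-olate (not isolated) | CCCCCCCCCCCCCCCC#C[O-].[Li+] | intermediate
10 | (heptadec-1-yn-1-yloxy)triisopropylsilane | CCCCCCCCCCCCCCCC#CO[Si](C(C)C)(C(C)C)C(C)C | intermediate
11 | (E)-4-[(tert-butyldimethylsilyl)oxy]-2-methoxy-3-methylbuta-1,3-dien-1-one (not isolated) | COC(=C=O)/C(C)=C/O[Si](C)(C)C(C)(C)C | intermediate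
12 | (±)-4-{(E)-1-[(tert-butyldimethylsilyl)oxy]prop-1-en-2-yl}-4-methoxy-2-pentadecyl-3-[(triisopropylsilyl)oxy]cyclobut-2-en-1-one (not isolated) | CCCCCCCCCCCCCCCC1=C(O[Si](C(C)C)(C(C)C)C(C)C)C(OC)(/C(C)=C/O[Si](C)(C)C(C)(C)C)C1=O | intermediate
13 | (3Z,5E)-6-[(tert-butyldimethylsilyl)oxy]-4-methoxy-5-methyl-2-pentadecyl-3-[(triisopropylsilyl)oxy]hexa-1,3,5-trien-1-one (not isolated) | CCCCCCCCCCCCCCCC(=C=O)/C(O[Si](C(C)C)(C(C)C)C(C)C)=C(/OC)\C(C)=C\O[Si](C)(C)C(C)(C)C | intermediate
14 | (±)-6-[(tert-butyldimethylsilyl)oxy]-4-methoxy-5-methyl-2-pentadecyl-3-[(triisopropylsilyl)oxy]cyclohexa-2,4-dien-1-one (not isolated) | CCCCCCCCCCCCCCCC1=C(O[Si](C(C)C)(C(C)C)C(C)C)C(OC)=C(C)C(O[Si](C)(C)C(C)(C)C)C1=O | intermediate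
15 | 2-[(tert-butyldimethylsilyl)oxy]-4-methoxy-3-methyl-6-pentadecyl-5-[(triisopropylsilyl)oxy]phenol | CCCCCCCCCCCCCCCc1c(O)c(O[Si](C)(C)C(C)(C)C)c(C)c(OC)c1O[Si](C(C)C)(C(C)C)C(C)C | intermediate
16 | (±)-2-[(tert-butyldimethylsilyl)oxy]-4-hydroxy-4-methoxy-3-methyl-6-pentadecyl-5-[(triisopropylsilyl)oxy]cyclohexa-2,5-dien-1-one (not isolated) | CCCCCCCCCCCCCCCC1=C(O[Si](C(C)C)(C(C)C)C(C)C)C(O)(OC)C(C)=C(O[Si](C)(C)C(C)(C)C)C1=O | intermediate
17 | 2-[(tert-butyldimethylsilyl)oxy]-3-methyl-6-pentadecyl-5-[(triisopropylsilyl)oxy]cyclohexa-2,5-diene-1,4-dione | CCCCCCCCCCCCCCCC1=C(O[Si](C(C)C)(C(C)C)C(C)C)C(=O)C(C)=C(O[Si](C)(C)C(C)(C)C)C1=O | intermediate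
18 | 2,5-dihydroxy-3-methyl-6-pentadecylcyclohexa-2,5-diene-1,4-dione | CCCCCCCCCCCCCCCC1=C(O)C(=O)C(C)=C(O)C1=O | target

## Count and risks
Total step count: 7. Longest linear sequence: 6 (steps 1, 2, 3, 5, 6, 7).

**Step 5.** The bimolecular capture of the transient ketene may lose to reclosure, ketene dimerisation or acylation of the product phenol, or the cascade may stall before the second ring opening.
- The fallback replaces the pericyclic cascade by a metal-templated insertion. It sets out from 1 and 10 and comes back at 18.
- MeLi (THF, −78 °C; aq NH4Cl) should convert 1 into 4-hydroxy-2,3-dimethoxy-4-methylcyclobut-2-en-1-one F1.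
- A trace of HCl in CH2Cl2 should turn this into 3-methoxy-4-methylcyclobut-3-ene-1,2-dione F2.
- ClCo(PPh3)3 (benzene, 25 °C) should insert monovalent cobalt into the bond between the two carbonyl carbons to give the trivalent cobalt metallacycle ClCo(PPh3)2[C(O)C(OMe)=C(Me)C(O)] F3.
- After chloride abstraction with AgBF4 in MeCN, alkyne 10 should insert into a cobalt–acyl bond. Reductive elimination should then release 2-methoxy-3-methyl-6-pentadecyl-5-[(triisopropylsilyl)oxy]cyclohexa-2,5-diene-1,4-dione F4.
- The orientation rests on pairing the nucleophilic alkyne carbon with the more electrophilic acyl carbon, the one next to C–OMe. This orientation is the fallback's own weak point.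
- Aqueous NaOH in EtOH, then HCl, should cleave both the silyl group and the vinylogous methyl ester to give 18.

**Step 4.** The carbenoid rearrangement may be incomplete, butyl addition to the dibromoketone may compete, or silylation may occur on carbon in place of oxygen.
- The fallback reaches the ynolate by oxidation of an acetylide instead of a carbenoid shift. It sets out from 7 and comes back at 9.
- i-Bu2AlH (CH2Cl2, −78 °C) should give hexadecanal F5.
- Dimethyl (1-diazo-2-oxopropyl)phosphonate with K2CO3 in MeOH (Ohira–Bestmann form of the Seyferth–Gilbert homologation) should give heptadec-1-yne F6.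
- n-BuLi (THF, −78 °C) should give lithium heptadec-1-yn-1-ide F7.
- LiOOt-Bu (from t-BuOOH and LiN(SiMe3)2, THF, −78 to 0 °C) should transfer oxygen to the acetylide carbon to give ynolate 9, which is silylated as in step 4.

**Step 6.** Water may attack at the wrong ring carbon, the silyl groups may be lost early, or the electron-rich ring may be over-oxidised.
- The fallback removes the silyl groups first and lets air do the oxidation. It sets out from 15 and comes back at 18.
- n-Bu4NF (THF, 0 °C, argon) should give 5-methoxy-6-methyl-3-pentadecylbenzene-1,2,4-triol F8.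
- Stirring under air should oxidise its para-dihydroxy pair to 2-hydroxy-5-methoxy-6-methyl-3-pentadecylcyclohexa-2,5-diene-1,4-dione F9.
- Aqueous NaOH in EtOH at reflux, then HCl, should replace the methoxy group by addition–elimination at the vinylogous ester to give 18.

## Further compounds
F1 | step 5 | (±)-4-hydroxy-2,3-dimethoxy-4-methylcyclobut-2-en-1-one | COC1=C(OC)C(C)(O)C1=O
F2 | step 5 | 3-methoxy-4-methylcyclobut-3-ene-1,2-dione | COC1=C(C)C(=O)C1=O
F3 | step 5 | ClCo(PPh3)2[C(O)C(OMe)=C(Me)C(O)], chlorobis(triphenylphosphine)(2-methoxy-3-methyl-1,4-dioxobut-2-ene-1,4-diyl)cobalt | COC1=C(C)C(=O)[Co-2](Cl)([P+](c2ccccc2)(c2ccccc2)c2ccccc2)([P+](c2ccccc2)(c2ccccc2)c2ccccc2)C1=O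
F4 | step 5 | 2-methoxy-3-methyl-6-pentadecyl-5-[(triisopropylsilyl)oxy]cyclohexa-2,5-diene-1,4-dione | CCCCCCCCCCCCCCCC1=C(O[Si](C(C)C)(C(C)C)C(C)C)C(=O)C(C)=C(OC)C1=O
F5 | step 4 | hexadecanal | CCCCCCCCCCCCCCCC=O
F6 | step 4 | heptadec-1-yne | CCCCCCCCCCCCCCCC#C
F7 | step 4 | lithium heptadec-1-yn-1-ide | CCCCCCCCCCCCCCCC#[C-].[Li+]
F8 | step 6 | 5-methoxy-6-methyl-3-pentadecylbenzene-1,2,4-triol | CCCCCCCCCCCCCCCc1c(O)c(O)c(C)c(OC)c1O
F9 | step 6 | 2-hydroxy-5-methoxy-6-methyl-3-pentadecylcyclohexa-2,5-diene-1,4-dione | CCCCCCCCCCCCCCCC1=C(O)C(=O)C(C)=C(OC)C1=O
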